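The constants first: the north flask stays closed and stirred at 40 °C, charged with 12 mM substrate and 0.02 mol% free enzyme, and the meeting asked what that charge will yield.

in all of them: substrate 12 mM

|  | free enzyme | temperature | remark | time |
|---|---|---|---|---|
| north | 0.02 mol% | 40 °C | the very flask that is asked about, followed so far |  |
| north-east | 0.01 mol% | 25 °C | run made earlier |  |
| flask | 0.02 mol% | 40 °C |  | 8.0 d |

| run | time / h | target / % |
|---|---|---|
| north | 15.0 | 37 |
| north | 30.0 | 55 |
| north | 60.0 | 66 |
| north | 96.0 | 72 |
| north | 192 | 82 |
| north-east | 3.00 | 5 |
| north-east | 6.00 | 6 |
| north-east | 12.0 | 14 |
| north-east | 20.0 | 17 |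
| north-east | 40.0 | 30 |

(each reading ± 1.5 percentage points)

- cedar: at 8.0 d take out 90% of the target then present, then wait 15 d
- larch: at 8.0 d raise the temperature by 15 K, then wait 15 d
- elm: change nothing and wait 15 d more
- birch: at 8.0 d add free enzyme, 100% of the amount charged, then wait 15 d

- removed target is counted in
- additions bring no volume worth counting

* target, in percent of the substrate first charged, at 8.0 d
* which option adds most target ("none" when 2 percentage points or less is all one gets) (cedar / larch / elm / birch / none)
* target present, with what was taken out counted in, in percent of the substrate first charged, after cedar
* target present, with what was taken out counted in, in percent of the substrate first charged, after birch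

**Minutes.** The chair noted that target in the north-east run climbs steadily to 30% at 40.0 h, whereas the north run slows hard. I reported that the north run made 0.0247 h⁻¹ of the charge in its first interval and 0.00104 h⁻¹ in its last, while mean substrate fell from 81.5% to 23.0%.

I therefore proposed the stall order, an apparent order: the logarithm of the fall in rate divided by the logarithm of the fall in substrate, here 2.50. It is a reading, with any enzyme loss lumped in. With that order held, I argued, what remains shrinks as elapsed time to the power of one over the order less one, and doubled enzyme counts as doubled waiting. From the last reading, my reckoning gave 91.1% for elm and 93.6% for birch. Target does not enter this rule, so I set cedar equal to elm.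

The forecaster put now at 82%, cedar at 94% and birch at 97%, and chose birch, holding that “Removing target changes little, so cedar gives about the same as waiting”. My figure for birch stood lower than that forecast.

**Result.** The flask gives 79.2% at 8.0 d, and birch is best, with 88.2%. Cedar reaches 83.7%, which is 10 percentage points below the forecast.

    free enzyme → unfolded enzyme (k = 1.23 × 10⁻⁶ s⁻¹, Ea = 184 kJ mol⁻¹)
    substrate + free enzyme → target + free enzyme, rate k2*[substrate]^3*[free enzyme]/(1 + ([substrate]/Kh2)^3) (10.1 mM, k = 76800 M⁻³ s⁻¹, Ea = 28.0 kJ mol⁻¹)
    (constants at 40 °C)

In the north flask, half of the target made by 8.0 d was made by 16.7 h, far sooner than the 160 h half-life of free enzyme. From 19.2 h to 192 h in the north flask, free enzyme fell by a factor of 2.15, smaller than the 12.4 that the decline of substrate gives at the stall order. For a neighbour flask charged at [substrate] = 7.2 mM with the same loading, so with [free enzyme] lowered in step, that order slows the clock so that 192 h corresponds to 53.5 h of the north run, between its readings of 55% and 66%. The computed neighbour flask gives 58.9%.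

(The earlier runs and the new flask come from a simulation for substances that don't exist, and the scatter is random.)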